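**Retrosynthetic overview**
1. Target acid 18 ⇐ primary alcohol 16 (oxidation) ⇐ 3,6-dihydro-1,2-dioxine 15 (saturation of C4=C5 sets C4).
2. The only ring is formed in one step by [4+2] cycloaddition of singlet oxygen to the (3E,5E)-dienol 14; the E,E geometry becomes the cis C3/C6 relationship.
3. Dienol 14 ⇐ two syn-carbocuprations with EtCu (alkyne 9 → iodide 11 → enyne 12 → 14, the second quenched with ethylene oxide), which fix both trisubstituted alkenes.
4. Alkyne 9 ⇐ acetylide + tosylate 8 ⇐ ester 6 ⇐ invertive SN2 coupling of the (S)-2-ethylhexyl Grignard reagent with (S)-lactate triflate.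
5. Stereocentres: C10 is bought in (S)-2-ethylhexanol and C8 comes from (S)-lactate. The ring centres come from the cycloaddition and the face-selective reduction; their sense relative to the side chain is not controlled and is secured by separating two diastereomers after step 10.

Assumption: (S)-2-ethylhexan-1-ol (1) is taken as a purchasable single enantiomer (lipase-resolved bulk alcohol).

**Step 1**
Reactants: 1 (2S)-2-ethylhexan-1-ol
Product: 2 (3S)-3-(bromomethyl)heptane
Conditions: CBr4, PPh3, CH2Cl2, 0 °C → rt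
Reagents that add atoms: carbon tetrabromide, BrC(Br)(Br)Br
Why: Appel bromination replaces the primary OH by SN2 at CH2 and leaves the neighbouring stereocentre untouched.

**Step 2**
Reactants: 3 tert-butyl (2S)-2-hydroxypropanoate
Product: 4 tert-butyl (2S)-2-[(trifluoromethanesulfonyl)oxy]propanoate
Conditions: Tf2O, 2,6-lutidine, CH2Cl2, −78 → 0 °C
Reagents that add atoms: trifluoromethanesulfonic anhydride, O=S(=O)(OS(=O)(=O)C(F)(F)F)C(F)(F)F
Why: O-sulfonylation with a hindered base does not break the C–O bond, so the (S) centre of the lactate is kept.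

**Step 3**
Reactants: 2 (3S)-3-(bromomethyl)heptane; 4 tert-butyl (2S)-2-[(trifluoromethanesulfonyl)oxy]propanoate
Product: 6 tert-butyl (2S,4S)-4-ethyl-2-methyloctanoate, via Grignard reagent 5 (not isolated)
Conditions: Mg, THF, 45 °C; then added to 4, ZnCl2 (5 mol %), THF, 0 °C
Reagents that add atoms: none
Why: The zinc-catalysed sp3–sp3 coupling of an α-triflyloxy ester with a Grignard reagent (through a triorganozincate) is a clean SN2 displacement with inversion, so the (S)-triflate gives the (2S)-methyl centre (the descriptor stays S because the priorities change) while the β-centre of the Grignard reagent is not involved.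

**Step 4**
Reactants: 6 tert-butyl (2S,4S)-4-ethyl-2-methyloctanoate
Product: 7 (2S,4S)-4-ethyl-2-methyloctan-1-ol
Conditions: LiAlH4, Et2O, 0 °C → rt
Reagents that add atoms: none
Why: Hydride reduction of the ester to the primary alcohol proceeds without enolisation, so both stereocentres are retained.

**Step 5**
Reactants: 7 (2S,4S)-4-ethyl-2-methyloctan-1-ol
Product: 8 (2S,4S)-4-ethyl-2-methyloctyl 4-methylbenzenesulfonate
Conditions: TsCl, pyridine, CH2Cl2, 0 °C → rt
Reagents that add atoms: 4-toluenesulfonyl chloride, Cc1ccc(cc1)S(=O)(=O)Cl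
Why: Tosylation of the primary alcohol activates C1 for SN2 displacement without touching a stereocentre.

**Step 6**
Reactants: 8 (2S,4S)-4-ethyl-2-methyloctyl 4-methylbenzenesulfonate
Product: 9 (4S,6S)-6-ethyl-4-methyldec-1-yne
Conditions: LiC≡CH·H2NCH2CH2NH2, DMSO, 15 °C → rt
Reagents that add atoms: lithium acetylide–ethylenediamine complex, [Li]C#C.NCCN
Why: SN2 alkynylation of a primary tosylate by lithium acetylide in DMSO is reliable for β-branched substrates and installs the terminal alkyne.

**Step 7**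
Reactants: 9 (4S,6S)-6-ethyl-4-methyldec-1-yne
Product: 11 (1E,4S,6S)-2,6-diethyl-1-iodo-4-methyldec-1-ene, via alkenylcopper 10 (not isolated)
Conditions: EtMgBr, CuBr·SMe2, Et2O/Me2S, −45 °C; then 9, −25 °C; then I2, THF, −78 → 0 °C
Reagents that add atoms: ethylmagnesium bromide, CC[Mg]Br; iodine, II
Why: Normant syn-carbocupration puts ethyl on the internal carbon and copper on the terminal carbon on the same side, and iodinolysis with retention gives the E iodide in which ethyl is cis to iodine.

**Step 8**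
Reactants: 11 (1E,4S,6S)-2,6-diethyl-1-iodo-4-methyldec-1-ene
Product: 12 (3E,6S,8S)-4,8-diethyl-6-methyldodec-3-en-1-yne
Conditions: HC≡CMgBr, ZnBr2, THF, 0 °C; then 11, Pd(PPh3)4 (5 mol %), rt
Reagents that add atoms: ethynylmagnesium bromide, C#C[Mg]Br
Why: Negishi coupling of the alkenyl iodide with ethynylzinc bromide under zerovalent palladium proceeds with retention of alkene geometry and gives the terminal enyne directly.

**Step 9**
Reactants: 12 (3E,6S,8S)-4,8-diethyl-6-methyldodec-3-en-1-yne
Product: 14 (3E,5E,8S,10S)-4,6,10-triethyl-8-methyltetradeca-3,5-dien-1-ol, via dienylcopper 13 (not isolated)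
Conditions: EtMgBr, CuBr·SMe2, Et2O/Me2S, −45 °C; then 12, −25 °C; then ethylene oxide, −78 → −20 °C; aq NH4Cl
Reagents that add atoms: ethylmagnesium bromide, CC[Mg]Br; ethylene oxide, C1CO1
Why: A second syn-carbocupration of the enyne's terminal alkyne (ethyl to the internal carbon) gives a dienylcopper that opens ethylene oxide with retention, so C3=C4 is E with ethyl cis to the CH2CH2OH arm.

**Step 10 (key step)**
Reactants: 14 (3E,5E,8S,10S)-4,6,10-triethyl-8-methyltetradeca-3,5-dien-1-ol
Product: 15 2-[(3S,6R)-4,6-diethyl-6-[(2S,4S)-4-ethyl-2-methyloctyl]-3,6-dihydro-1,2-dioxin-3-yl]ethan-1-ol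
Conditions: O2, hν (visible), tetraphenylporphyrin (1 mol %), CH2Cl2, −30 °C; chromatography
Reagents that add atoms: dioxygen, O=O
Why: Suprafacial [4+2] cycloaddition of singlet oxygen to the s-cis E,E-diene puts the two outside groups (CH2CH2OH at C3, octyl chain at C6) cis on the new ring, but the remote side-chain centres give no useful facial bias, so 15 is expected with its (3R,6S) ring diastereomer in about equal amounts and is separated from it on silica or by HPLC.

**Step 11**
Reactants: 15 2-[(3S,6R)-4,6-diethyl-6-[(2S,4S)-4-ethyl-2-methyloctyl]-3,6-dihydro-1,2-dioxin-3-yl]ethan-1-ol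
Product: 16 2-[(3S,4S,6R)-4,6-diethyl-6-[(2S,4S)-4-ethyl-2-methyloctyl]-1,2-dioxan-3-yl]ethan-1-ol
Conditions: KO2CN=NCO2K (large excess, in portions), AcOH, MeOH/CH2Cl2, 0 °C → rt
Reagents that add atoms: none
Why: Diimide reduction saturates C=C without cleaving O–O and should deliver both hydrogens mainly to the ring face anti to the two cis substituents (the face of C3–H and the C6 ethyl), so the C4 ethyl ends cis to them (4S), with the minor 4-epimer removed by chromatography.

**Step 12**
Reactants: 16 2-[(3S,4S,6R)-4,6-diethyl-6-[(2S,4S)-4-ethyl-2-methyloctyl]-1,2-dioxan-3-yl]ethan-1-ol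
Product: 18 2-[(3S,4S,6R)-4,6-diethyl-6-[(2S,4S)-4-ethyl-2-methyloctyl]-1,2-dioxan-3-yl]acetic acid, via aldehyde 17 (not isolated)
Conditions: TEMPO (20 mol %), PhI(OAc)2 (2.2 equiv), MeCN/H2O, rt
Reagents that add atoms: water, O
Why: The oxoammonium oxidation (TEMPO/PhI(OAc)2 in wet MeCN) takes the primary alcohol through the aldehyde hydrate to the acid under near-neutral conditions that leave the dialkyl peroxide and all stereocentres intact.

**Compound list**
1 | (2S)-2-ethylhexan-1-ol | CCCC[C@H](CC)CO | starting material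
2 | (3S)-3-(bromomethyl)heptane | CCCC[C@H](CC)CBr | intermediate
3 | tert-butyl (2S)-2-hydroxypropanoate | C[C@H](O)C(=O)OC(C)(C)C | starting material
4 | tert-butyl (2S)-2-[(trifluoromethanesulfonyl)oxy]propanoate | C[C@H](OS(=O)(=O)C(F)(F)F)C(=O)OC(C)(C)C | intermediate
5 | [(2S)-2-ethylhexyl]magnesium bromide | CCCC[C@H](CC)C[Mg]Br | intermediate
6 | tert-butyl (2S,4S)-4-ethyl-2-methyloctanoate | CCCC[C@H](CC)C[C@H](C)C(=O)OC(C)(C)C | intermediate
7 | (2S,4S)-4-ethyl-2-methyloctan-1-ol | CCCC[C@H](CC)C[C@H](C)CO | intermediate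
8 | (2S,4S)-4-ethyl-2-methyloctyl 4-methylbenzenesulfonate | CCCC[C@H](CC)C[C@H](C)COS(=O)(=O)c1ccc(C)cc1 | intermediate
9 | (4S,6S)-6-ethyl-4-methyldec-1-yne | CCCC[C@H](CC)C[C@H](C)CC#C | intermediate
10 | [(1E,4S,6S)-2,6-diethyl-4-methyldec-1-en-1-yl]copper | CCCC[C@H](CC)C[C@H](C)C/C(CC)=C/[Cu] | intermediate
11 | (1E,4S,6S)-2,6-diethyl-1-iodo-4-methyldec-1-ene | CCCC[C@H](CC)C[C@H](C)C/C(CC)=C/I | intermediate
12 | (3E,6S,8S)-4,8-diethyl-6-methyldodec-3-en-1-yne | CCCC[C@H](CC)C[C@H](C)C/C(CC)=C/C#C | intermediate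
13 | [(1E,3E,6S,8S)-2,4,8-triethyl-6-methyldodeca-1,3-dien-1-yl]copper | CCCC[C@H](CC)C[C@H](C)C/C(CC)=C/C(CC)=C/[Cu] | intermediate
14 | (3E,5E,8S,10S)-4,6,10-triethyl-8-methyltetradeca-3,5-dien-1-ol | CCCC[C@H](CC)C[C@H](C)C/C(CC)=C/C(CC)=C/CCO | intermediate
15 | 2-[(3S,6R)-4,6-diethyl-6-[(2S,4S)-4-ethyl-2-methyloctyl]-3,6-dihydro-1,2-dioxin-3-yl]ethan-1-ol | CCCC[C@H](CC)C[C@H](C)C[C@]1(CC)C=C(CC)[C@H](CCO)OO1 | intermediate
16 | 2-[(3S,4S,6R)-4,6-diethyl-6-[(2S,4S)-4-ethyl-2-methyloctyl]-1,2-dioxan-3-yl]ethan-1-ol | CCCC[C@H](CC)C[C@H](C)C[C@]1(CC)C[C@H](CC)[C@H](CCO)OO1 | intermediate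
17 | 2-[(3S,4S,6R)-4,6-diethyl-6-[(2S,4S)-4-ethyl-2-methyloctyl]-1,2-dioxan-3-yl]acetaldehyde | CCCC[C@H](CC)C[C@H](C)C[C@]1(CC)C[C@H](CC)[C@H](CC=O)OO1 | intermediate
18 | 2-[(3S,4S,6R)-4,6-diethyl-6-[(2S,4S)-4-ethyl-2-methyloctyl]-1,2-dioxan-3-yl]acetic acid | CCCC[C@H](CC)C[C@H](C)C[C@]1(CC)C[C@H](CC)[C@H](CC(=O)O)OO1 | target

**Count**
Total steps: 12. Longest linear sequence: 11 (steps 1 and 3–12 from 1; step 2 is the side branch from 3).

**The three steps most likely to fail**

Step 9. The enyne C–H is acidic and may be metalated instead of carbocuprated, and the dienylcopper may react sluggishly with ethylene oxide. The fallback replaces carbometalation by two cross-couplings and sets out from 11. Lithium–iodine exchange (t-BuLi, Et2O, −78 °C) gives the alkenyllithium F1, and ZnBr2 converts it into the alkenylzinc bromide F2. Trans-selective Negishi coupling of this with tert-butyl[(4,4-dibromobut-3-en-1-yl)oxy]dimethylsilane F3 (from commercial 3-[(tert-butyldimethylsilyl)oxy]propanal, CBr4, PPh3) under PdCl2(DPEphos) replaces only the bromine trans to the oxygenated chain and gives the (3Z)-bromodiene silyl ether F4. A second Negishi coupling with Et2Zn under Pd(t-Bu3P)2 exchanges the remaining bromine for ethyl with retention to give the silyl ether F5, and TBAF in THF returns to the route at 14.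

Step 10. This is the most critical step: the crowded, partly twisted diene may give ene hydroperoxides instead of the endoperoxide, and half of the cycloadduct is the unwanted ring diastereomer. The fallback for the chemoselectivity problem sets out from 14, which is silylated (Et3SiCl, imidazole) to the triethylsilyl ether F6. This is oxygenated with ground-state O2 under catalysis by the aminium salt (4-BrC6H4)3N·SbCl6 in CH2Cl2 at −78 °C; this is a radical-cation chain [4+2] oxygenation with no ene channel, though its stereospecificity must be checked. It gives the dihydrodioxine silyl ether F7, and HF·pyridine in THF returns to the route at 15. The facial problem remains and is still solved by separation.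

Step 11. Diimide reduces trisubstituted alkenes slowly, and the face selectivity at C4 is only expected, not assured. The fallback sets out from 15 and changes both order and reductant. Oxidation first (TEMPO, PhI(OAc)2, MeCN/H2O) passes through the unsaturated aldehyde F8 (not isolated) to the dihydrodioxine acid F9. The ring alkene is then saturated on a metal surface (H2 1 atm, Pt/C, EtOAc, 0 °C, stopped after one equivalent, relying on the known survival of 1,2-dioxanes of this class in brief heterogeneous hydrogenation), which should add from the same less hindered face and returns to the route at 18.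

**Further compounds**
F1 | step 9 | [(1E,4S,6S)-2,6-diethyl-4-methyldec-1-en-1-yl]lithium | CCCC[C@H](CC)C[C@H](C)C/C(CC)=C/[Li]
F2 | step 9 | bromo[(1E,4S,6S)-2,6-diethyl-4-methyldec-1-en-1-yl]zinc | CCCC[C@H](CC)C[C@H](C)C/C(CC)=C/[Zn]Br
F3 | step 9 | tert-butyl[(4,4-dibromobut-3-en-1-yl)oxy]dimethylsilane | BrC(Br)=CCCO[Si](C)(C)C(C)(C)C
F4 | step 9 | tert-butyl{[(3Z,5E,8S,10S)-4-bromo-6,10-diethyl-8-methyltetradeca-3,5-dien-1-yl]oxy}dimethylsilane | CCCC[C@H](CC)C[C@H](C)C/C(CC)=C/C(Br)=C/CCO[Si](C)(C)C(C)(C)C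
F5 | step 9 | tert-butyl{[(3E,5E,8S,10S)-4,6,10-triethyl-8-methyltetradeca-3,5-dien-1-yl]oxy}dimethylsilane | CCCC[C@H](CC)C[C@H](C)C/C(CC)=C/C(CC)=C/CCO[Si](C)(C)C(C)(C)C
F6 | step 10 | triethyl{[(3E,5E,8S,10S)-4,6,10-triethyl-8-methyltetradeca-3,5-dien-1-yl]oxy}silane | CCCC[C@H](CC)C[C@H](C)C/C(CC)=C/C(CC)=C/CCO[Si](CC)(CC)CC
F7 | step 10 | triethyl{2-[(3S,6R)-4,6-diethyl-6-[(2S,4S)-4-ethyl-2-methyloctyl]-3,6-dihydro-1,2-dioxin-3-yl]ethoxy}silane | CCCC[C@H](CC)C[C@H](C)C[C@]1(CC)C=C(CC)[C@H](CCO[Si](CC)(CC)CC)OO1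
F8 | step 11 | 2-[(3S,6R)-4,6-diethyl-6-[(2S,4S)-4-ethyl-2-methyloctyl]-3,6-dihydro-1,2-dioxin-3-yl]acetaldehyde | CCCC[C@H](CC)C[C@H](C)C[C@]1(CC)C=C(CC)[C@H](CC=O)OO1
F9 | step 11 | 2-[(3S,6R)-4,6-diethyl-6-[(2S,4S)-4-ethyl-2-methyloctyl]-3,6-dihydro-1,2-dioxin-3-yl]acetic acid | CCCC[C@H](CC)C[C@H](C)C[C@]1(CC)C=C(CC)[C@H](CC(=O)O)OO1
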